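The C40 polyene is cut at C7=C8 and C7'=C8' into crocetin dialdehyde and two identical (R)-α-cyclogeranyl sulfones. Each ε-ring is treated as a 2,6-dimethylcyclohexa-2,5-diene in which C6 sits on the mirror plane, with the saturated CMe2–CH2 pair (C1–C2) on one side and the intact CMe=CH olefin (C5=C4) on the other. A catalyst-controlled Markovnikov hydromethylation of one enantiotopic olefin (H to C2, CH3 to C1) therefore creates the gem-dimethyl carbon, keeps the C4=C5 olefin and fixes C6 as R in one operation. Its precursor is the achiral Birch-derived ester 4, methyl 2,6-dimethylcyclohexa-2,5-diene-1-carboxylate, two steps from 2,6-dimethylbenzoic acid.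

Key step: step 3

Remark: the target is read as all-E (6R,6'R)-ε,ε-carotene, which is C2-symmetric, so one ring enantiomer serves both ends. The fragment structures were checked and needed no correction: the sulfones supply C7 and C7', the dialdehyde supplies C8 to C8' (10 + 20 + 10 carbons). Carotenoid numbering is used for all ring fragments, so the carboxyl carbon of 3–6 becomes C7.

Remark on the precursor: the methyl ester is kept as the spectator group on C6. It is installed without base, it removes the acidic proton, its carbonyl can bind nickel next to the radical centre, and it is one reduction away from the C7 carbinol.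

Assumption: which antipode of the bis(oxazoline) ligand gives the R ester cannot be predicted with confidence. The one to use would be assigned by the first experiment.

Step 1
Reactants: 1 2,6-dimethylbenzoic acid
Product: 3 2,6-dimethylcyclohexa-2,5-diene-1-carboxylic acid, via dilithium enediolate 2 (not isolated)
Conditions: Li (3.5 equiv), NH3(l)/THF, –78 °C; solid NH4Cl; then aq HCl to pH 3, 0 °C
Reagents that add atoms: none
Why: Birch reduction of a benzoate places the two new hydrogens on the carboxyl-bearing carbon and the carbon para to it, and kinetic protonation of enediolate 2 at the carbon next to the carboxylate on NH4Cl quench should leave both methyl-bearing olefins unconjugated.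

Step 2
Reactants: 3 2,6-dimethylcyclohexa-2,5-diene-1-carboxylic acid
Product: 4 methyl 2,6-dimethylcyclohexa-2,5-diene-1-carboxylate
Conditions: Me3SiCHN2 (hexanes), toluene/MeOH 4:1, 0 °C → rt; used promptly under argon
Reagents that add atoms: (trimethylsilyl)diazomethane, C[Si](C)(C)C=[N+]=[N-]
Why: Methyl esterification with (trimethylsilyl)diazomethane in methanol proceeds by proton transfer from the acid and SN2 attack of the carboxylate on the methyldiazonium ion, so neither base nor strong acid meets the doubly allylic C6–H and the skipped diene should neither conjugate nor aromatise.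

Step 3
Reactants: 4 methyl 2,6-dimethylcyclohexa-2,5-diene-1-carboxylate; 5 iodomethane
Product: 6 methyl (1R)-2,6,6-trimethylcyclohex-2-ene-1-carboxylate (methyl (R)-α-cyclogeranate)
Conditions: Fe(acac)3 (30 mol %), NiBr2·diglyme (10 mol %), 2,2'-isopropylidenebis(4-phenyl-2-oxazoline) (12 mol %, the enantiomer that gives the R ester), Mn powder (20 mol %), Ph(iPrO)SiH2 (1.5 equiv, slow addition), MeI (1.3 equiv), 1,2-dichloroethane/DMPU, 0 °C → rt
Reagents that add atoms: iodomethane (compound 5), CI
Why: Proposed new method: the iron hydride made from Fe(acac)3 and the silane should deliver a hydrogen atom reversibly to C2 (or, equivalently, C4), so that either enantiotopic olefin becomes a tertiary radical at C1 (or C5), while the bis(oxazoline)-bound monovalent nickel adds CH3I and is reduced by the divalent iron left behind by the hydrogen-atom transfer to a divalent nickel–methyl, which traps the radical and forms the C1–CH3 bond by reductive elimination from trivalent nickel, the overall change being redox-neutral. The closest known reaction types are the iron-hydride/nickel dual-catalytic Markovnikov hydroalkylation of trisubstituted olefins that builds quaternary carbons and catalytic enantioselective desymmetrisations of Birch-derived cyclohexa-2,5-dienes; their combination into an enantiotopic-group-selective hydromethylation is not known. No ring is closed and the new quaternary carbon C1 is not stereogenic: the only new stereocentre is C6, whose configuration is decided by which olefin is methylated, that is by the chiral nickel complex choosing between two enantiomeric radicals that stay in equilibrium through the reversible hydrogen-atom transfer, with a five-membered chelate from nickel on C1 to the ester carbonyl on C6 expected to rigidify the selecting transition state. Any S ester that forms still contains the olefin the catalyst prefers and should be methylated again to the achiral 2,2,6,6-tetramethyl ester faster than the R ester, so running slightly past full conversion of 4 should raise the enantiomeric purity of 6. Markovnikov regiochemistry is secured by tertiary over secondary radical formation at the CMe=CH olefins, and the stop at mono-addition by the slower nickel capture at C5 of 6 once C6 is flanked by the new quaternary C1. The chief liability is hydrogen abstraction from the doubly allylic C3–H2 and C6–H bonds, leading to methyl 2,6-dimethylbenzoate, which low temperature, low iron loading and slow silane addition are meant to suppress.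

Step 4
Reactants: 6 methyl (1R)-2,6,6-trimethylcyclohex-2-ene-1-carboxylate
Product: 7 [(1R)-2,6,6-trimethylcyclohex-2-en-1-yl]methanol ((R)-α-cyclogeraniol)
Conditions: LiAlH4, Et2O, 0 °C; H2O, aq NaOH work-up
Reagents that add atoms: none
Why: Hydride reduction of the ester to the primary alcohol with LiAlH4, in which addition to the carbonyl is much faster than deprotonation at the hindered C6–H, so the stereocentre from step 3 should pass through unchanged.

Step 5
Reactants: 7 [(1R)-2,6,6-trimethylcyclohex-2-en-1-yl]methanol; 8 1-phenyl-1H-tetrazole-5-thiol
Product: 9 1-phenyl-5-({[(1R)-2,6,6-trimethylcyclohex-2-en-1-yl]methyl}sulfanyl)-1H-tetrazole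
Conditions: PPh3, DIAD, THF, 0 °C → rt
Reagents that add atoms: 1-phenyl-1H-tetrazole-5-thiol (compound 8), SC1=NN=NN1c1ccccc1
Why: Mitsunobu thioetherification, in which the alkoxyphosphonium ion of the primary alcohol is displaced at C7 by the acidic heteroaryl thiol in an SN2 step that does not involve C6.

Step 6
Reactants: 9 1-phenyl-5-({[(1R)-2,6,6-trimethylcyclohex-2-en-1-yl]methyl}sulfanyl)-1H-tetrazole
Product: 11 1-phenyl-5-({[(1R)-2,6,6-trimethylcyclohex-2-en-1-yl]methyl}sulfonyl)-1H-tetrazole, via sulfoxide 10 (not isolated)
Conditions: (NH4)6Mo7O24·4H2O (10 mol %), 30% aq H2O2 (5 equiv), EtOH, 0 °C → rt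
Reagents that add atoms: hydrogen peroxide, OO
Why: Molybdate-catalysed peroxide oxidation of a sulfide to the sulfone through the sulfoxide, in which the peroxomolybdate oxidises sulfur far faster than an isolated trisubstituted olefin without a directing hydroxyl group, so the C4=C5 bond should survive.

Step 7
Reactants: 11 1-phenyl-5-({[(1R)-2,6,6-trimethylcyclohex-2-en-1-yl]methyl}sulfonyl)-1H-tetrazole (2.4 equiv); 12 crocetin dialdehyde (all-E 2,6,11,15-tetramethylhexadeca-2,4,6,8,10,12,14-heptaenedial)
Product: 14 (6R,6'R)-ε,ε-carotene, via mono-olefinated aldehyde 13 (not isolated)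
Conditions: KN(SiMe3)2 (2.5 equiv), THF, –78 °C; then 12 in THF, –78 °C → rt, argon, dark; aq NH4Cl
Reagents that add atoms: none
Why: Double Julia–Kocienski olefination, in which each potassium sulfonyl carbanion adds to an aldehyde of 12 and Smiles transfer of the tetrazole to oxygen followed by loss of SO2 and tetrazolate should give the C7=C8 and C7'=C8' olefins with the E preference typical of 1-phenyltetrazolyl sulfones, while C6 and C6', which carry only a non-acidic allylic hydrogen, are untouched.

Compound list
1 | 2,6-dimethylbenzoic acid | Cc1cccc(C)c1C(=O)O | starting material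
2 | dilithium (2,6-dimethylcyclohexa-2,5-dien-1-ylidene)methanediolate (Birch enediolate) | CC1=CCC=C(C)C1=C([O-])[O-].[Li+].[Li+] | intermediate
3 | 2,6-dimethylcyclohexa-2,5-diene-1-carboxylic acid | CC1=CCC=C(C)C1C(=O)O | intermediate
4 | methyl 2,6-dimethylcyclohexa-2,5-diene-1-carboxylate | CC1=CCC=C(C)C1C(=O)OC | intermediate
5 | iodomethane | CI | starting material
6 | methyl (1R)-2,6,6-trimethylcyclohex-2-ene-1-carboxylate | CC1=CCCC(C)(C)[C@H]1C(=O)OC | intermediate
7 | [(1R)-2,6,6-trimethylcyclohex-2-en-1-yl]methanol | CC1=CCCC(C)(C)[C@H]1CO | intermediate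
8 | 1-phenyl-1H-tetrazole-5-thiol | SC1=NN=NN1c1ccccc1 | starting material
9 | 1-phenyl-5-({[(1R)-2,6,6-trimethylcyclohex-2-en-1-yl]methyl}sulfanyl)-1H-tetrazole | CC1=CCCC(C)(C)[C@H]1CSC2=NN=NN2c3ccccc3 | intermediate
10 | 1-phenyl-5-({[(1R)-2,6,6-trimethylcyclohex-2-en-1-yl]methyl}sulfinyl)-1H-tetrazole (both configurations at sulfur) | CC1=CCCC(C)(C)[C@H]1CS(=O)C2=NN=NN2c3ccccc3 | intermediate
11 | 1-phenyl-5-({[(1R)-2,6,6-trimethylcyclohex-2-en-1-yl]methyl}sulfonyl)-1H-tetrazole | CC1=CCCC(C)(C)[C@H]1CS(=O)(=O)C2=NN=NN2c3ccccc3 | intermediate
12 | crocetin dialdehyde | O=C/C(C)=C/C=C/C(C)=C/C=C/C=C(C)/C=C/C=C(C)/C=O | starting material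
13 | (6R)-8'-apo-ε-caroten-8'-al, all-E (C30 aldehyde from one olefination) | CC1=CCCC(C)(C)[C@H]1/C=C/C(C)=C/C=C/C(C)=C/C=C/C=C(C)/C=C/C=C(C)/C=O | intermediate
14 | (6R,6'R)-ε,ε-carotene, all-E | CC1=CCCC(C)(C)[C@H]1/C=C/C(C)=C/C=C/C(C)=C/C=C/C=C(C)/C=C/C=C(C)/C=C/[C@H]1C(C)=CCCC1(C)C | target

Total step count: 7. Longest linear sequence: 7 steps (1 → 14).

Steps most likely to fail

Step 3. The nickel complex may fail to distinguish the two enantiotopic olefins, or the diene may aromatise through hydrogen abstraction before the radical is captured. The fallback sets out from 4 and comes back at 7. It gives up the chiral catalysis and installs the methyl group in racemic form by the known iron-hydride radical hydromethylation of unactivated olefins. Treating 4 with Fe(acac)3, PhSiH3 and formaldehyde methanesulfonylhydrazone (made in the flask from aqueous formaldehyde and methanesulfonyl hydrazide) in THF/MeOH would give the hydrazide adduct methyl 6-{[2-(methanesulfonyl)hydrazin-1-yl]methyl}-2,6-dimethylcyclohex-2-ene-1-carboxylate F1. Warming F1 in methanol should expel methanesulfinic acid and dinitrogen to leave racemic methyl 2,6,6-trimethylcyclohex-2-ene-1-carboxylate F2. Ester cleavage with KOSiMe3 in THF would give racemic 2,6,6-trimethylcyclohex-2-ene-1-carboxylic acid F3. This would be resolved classically by crystallising the (R)-1-phenylethylammonium salt of the R acid F4 (or the salt of the antipodal amine, whichever crystallises with the R acid). Dilute HCl would release (1R)-2,6,6-trimethylcyclohex-2-ene-1-carboxylic acid F5, and LiAlH4 in Et2O would reduce it to 7.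

Step 7. The second olefination may stall on the sparingly soluble, base-sensitive polyene dialdehyde, and E geometry at C7=C8 may erode. The fallback sets out from 11 and comes back at 14. It closes the polyene by the classical C15 + C10 + C15 Wittig coupling at C11=C12 instead. Julia–Kocienski olefination of 11 with the small, soluble (E)-4-acetoxy-2-methylbut-2-enal (KN(SiMe3)2, THF, –78 °C) would give (2E,4E)-3-methyl-5-[(1R)-2,6,6-trimethylcyclohex-2-en-1-yl]penta-2,4-dien-1-yl acetate F6. PPh3·HBr in methanol should ionise the allylic acetate and give {(2E,4E)-3-methyl-5-[(1R)-2,6,6-trimethylcyclohex-2-en-1-yl]penta-2,4-dien-1-yl}triphenylphosphonium bromide F7. Double Wittig reaction of F7 with (2E,4E,6E)-2,7-dimethylocta-2,4,6-trienedial (NaOMe, CH2Cl2/MeOH), followed by thermal equilibration of any 11Z isomers in hot heptane, would give 14.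

Step 5. The SN2 displacement at the doubly β-branched primary carbon C7 may be sluggish, so that the alkoxyphosphonium intermediate is diverted to elimination or to adducts of the azo reagent. The fallback sets out from 7 and comes back at 9. It reverses the order of C–S bond formation so that the hindered carbon meets a small nucleophile and the heteroaryl–sulfur bond is made last. Mitsunobu reaction of 7 with thioacetic acid (PPh3, DIAD, THF) would give S-{[(1R)-2,6,6-trimethylcyclohex-2-en-1-yl]methyl} ethanethioate F8. K2CO3 in degassed methanol would release [(1R)-2,6,6-trimethylcyclohex-2-en-1-yl]methanethiol F9. F9 would be arylated in the same flask with 5-chloro-1-phenyl-1H-tetrazole by nucleophilic aromatic substitution to give 9.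

Further compounds
F1 | step 3 | methyl 6-{[2-(methanesulfonyl)hydrazin-1-yl]methyl}-2,6-dimethylcyclohex-2-ene-1-carboxylate (racemic, diastereomer mixture) | CC1=CCCC(C)(CNNS(C)(=O)=O)C1C(=O)OC
F2 | step 3 | racemic methyl 2,6,6-trimethylcyclohex-2-ene-1-carboxylate | CC1=CCCC(C)(C)C1C(=O)OC
F3 | step 3 | racemic 2,6,6-trimethylcyclohex-2-ene-1-carboxylic acid | CC1=CCCC(C)(C)C1C(=O)O
F4 | step 3 | (R)-1-phenylethylammonium (1R)-2,6,6-trimethylcyclohex-2-ene-1-carboxylate | CC1=CCCC(C)(C)[C@H]1C(=O)[O-].C[C@@H]([NH3+])c1ccccc1
F5 | step 3 | (1R)-2,6,6-trimethylcyclohex-2-ene-1-carboxylic acid | CC1=CCCC(C)(C)[C@H]1C(=O)O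
F6 | step 7 | (2E,4E)-3-methyl-5-[(1R)-2,6,6-trimethylcyclohex-2-en-1-yl]penta-2,4-dien-1-yl acetate | CC1=CCCC(C)(C)[C@H]1/C=C/C(C)=C/COC(C)=O
F7 | step 7 | {(2E,4E)-3-methyl-5-[(1R)-2,6,6-trimethylcyclohex-2-en-1-yl]penta-2,4-dien-1-yl}triphenylphosphonium bromide | CC1=CCCC(C)(C)[C@H]1/C=C/C(C)=C/C[P+](c1ccccc1)(c1ccccc1)c1ccccc1.[Br-]
F8 | step 5 | S-{[(1R)-2,6,6-trimethylcyclohex-2-en-1-yl]methyl} ethanethioate | CC1=CCCC(C)(C)[C@H]1CSC(C)=O
F9 | step 5 | [(1R)-2,6,6-trimethylcyclohex-2-en-1-yl]methanethiol | CC1=CCCC(C)(C)[C@H]1CS
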